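**Retrosynthetic overview**

1. The target is cut at the C(sp3)–C(sp2) bond between the homoallylic CH2 of the terpenoid chain and the olefinic carbon that carries CH2OH. This gives a C16 homoallyl bromide (cyclohexene ring already in place, used as its Grignard reagent) and a C9 alkynol, HOCH2–C≡C–CH2–CH(OTBS)–(3-furyl), of (S) configuration.
2. Enabling feature: the primary allylic hydroxyl on that olefinic carbon (the O–CH2–C(=CH) unit of the target). As the magnesium alkoxide of a 2-alkyn-1-ol it directs a copper-catalysed anti-carbomagnesiation, so the bond and the geometry of the hydroxymethyl-bearing trisubstituted olefin arise in one operation from a geometry-free alkyne.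
3. C16 fragment: dihydro-β-ionone → terminal alkyne → syn-methylalumination/oxirane opening ((E)-olefin) → bromide. C9 fragment: furan-3-carbaldehyde → catalytic asymmetric propargylation (the only stereocentre) → TBS ether → hydroxymethylation.
4. Rings: the carbocycle is bought with dihydro-β-ionone and no ring is closed in the union. The 2(5H)-furanone is formed last from the 3-furyl ring (singlet oxygen to the γ-hydroxybutenolide, borohydride reduction and relactonisation), followed by desilylation.

Key step: step 7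

Remark: the SMILES is read as the (S)-carbinol with E geometry at both trisubstituted olefins (CH2OH cis to the vinylic hydrogen); dihydro-β-ionone, furan-3-carbaldehyde, allenylboronic acid pinacol ester and (S)-TRIP are taken as purchasable.

**Route**

Step 1
Reactants: 1 dihydro-β-ionone [4-(2,6,6-trimethylcyclohex-1-en-1-yl)butan-2-one]
Product: 5 terminal alkyne 2-(but-3-yn-1-yl)-1,3,3-trimethylcyclohex-1-ene, via lithium enolate 2 (not isolated), via enol phosphate 3 (not isolated), via lithium acetylide 4 (not isolated)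
Conditions: LiN(i-Pr)2 (1.05 equiv), THF, −78 °C; ClP(O)(OEt)2, −78 °C → rt; LiN(i-Pr)2 (2.3 equiv), THF, −78 °C → rt; H2O
Reagents that add atoms: none
Why: Kinetic deprotonation of the methyl ketone at −78 °C should give the terminal enolate, and its O-phosphorylation followed by base-induced elimination of diethyl phosphate (Negishi enol phosphate route from methyl ketones to 1-alkynes) is driven by formation of the lithium acetylide; no stereocentre is involved.

Step 2
Reactants: 5 terminal alkyne 2-(but-3-yn-1-yl)-1,3,3-trimethylcyclohex-1-ene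
Product: 8 (E)-4-methyl-6-(2,6,6-trimethylcyclohex-1-en-1-yl)hex-3-en-1-ol, via alkenylalane 6 (not isolated), via lithium alanate 7 (not isolated)
Conditions: Me3Al (2 equiv), Cp2ZrCl2 (0.25 equiv), ClCH2CH2Cl, rt; volatiles removed; n-BuLi, hexane–THF, −78 → 0 °C; oxirane, 0 °C → rt; H2O
Reagents that add atoms: trimethylaluminium C[Al](C)C; oxirane C1CO1
Why: Zirconocene-catalysed methylalumination (Negishi carboalumination) adds CH3 and Al syn across the terminal alkyne with Al at the terminus, and the derived alkenylalanate opens oxirane with retention, so the (E)-trisubstituted olefin follows from the mechanism and not from a selectivity that has to be tuned.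

Step 3
Reactants: 8 (E)-4-methyl-6-(2,6,6-trimethylcyclohex-1-en-1-yl)hex-3-en-1-ol
Product: 9 2-[(E)-6-bromo-3-methylhex-3-en-1-yl]-1,3,3-trimethylcyclohex-1-ene
Conditions: CBr4, PPh3, CH2Cl2, 0 °C
Reagents that add atoms: tetrabromomethane BrC(Br)(Br)Br
Why: The Appel reaction converts the unhindered primary alcohol by SN2 displacement of an alkoxyphosphonium ion under neutral conditions that should leave both olefins untouched.

Step 4
Reactants: 10 furan-3-carbaldehyde
Product: 12 (S)-1-(furan-3-yl)but-3-yn-1-ol, via borate ester 11 (not isolated)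
Conditions: allenylboronic acid pinacol ester (1.5 equiv), (S)-TRIP [(S)-3,3'-bis(2,4,6-triisopropylphenyl)-1,1'-binaphthyl-2,2'-diyl hydrogen phosphate] (5 mol %), 4 Å molecular sieves, toluene, 0 °C; aqueous work-up
Reagents that add atoms: allenylboronic acid pinacol ester C=C=CB1OC(C)(C)C(C)(C)O1
Why: Chiral phosphoric acid-catalysed propargylation (SE2' addition of the allenylboronate through a closed six-membered chair transition state in which the acid binds a boronate oxygen and the formyl hydrogen) is expected, by analogy with aryl aldehydes, to deliver the propargyl group to the Si face under control of the (S)-configured acid and so to set the (S)-carbinol, the only stereocentre of the target.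

Step 5
Reactants: 12 (S)-1-(furan-3-yl)but-3-yn-1-ol
Product: 13 (S)-tert-butyl{[1-(furan-3-yl)but-3-yn-1-yl]oxy}dimethylsilane
Conditions: TBSCl, imidazole, DMF, rt
Reagents that add atoms: tert-butyldimethylsilyl chloride CC(C)(C)[Si](C)(C)Cl
Why: Standard silylation of a secondary alcohol gives an ether that should survive organolithium, Grignard, singlet-oxygen and borohydride conditions and later keeps this hydroxyl out of the lactonisation of step 9; the stereocentre is not touched.

Step 6
Reactants: 13 (S)-tert-butyl{[1-(furan-3-yl)but-3-yn-1-yl]oxy}dimethylsilane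
Product: 15 (S)-5-[(tert-butyldimethylsilyl)oxy]-5-(furan-3-yl)pent-2-yn-1-ol, via lithium acetylide 14 (not isolated)
Conditions: n-BuLi (1.05 equiv), THF, −78 °C; (CH2O)n, −78 °C → rt; H2O
Reagents that add atoms: paraformaldehyde (as formaldehyde) C=O
Why: Deprotonation of the terminal alkyne, far more acidic than the furan α-hydrogens, and addition of the lithium acetylide to formaldehyde is the standard hydroxymethylation of 1-alkynes.

Step 7
Reactants: 9 2-[(E)-6-bromo-3-methylhex-3-en-1-yl]-1,3,3-trimethylcyclohex-1-ene; 15 (S)-5-[(tert-butyldimethylsilyl)oxy]-5-(furan-3-yl)pent-2-yn-1-ol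
Product: 19 (2E,5E)-2-[(3S)-3-[(tert-butyldimethylsilyl)oxy]-3-(furan-3-yl)propylidene]-6-methyl-8-(2,6,6-trimethylcyclohex-1-en-1-yl)oct-5-en-1-ol, via chloromagnesium alkoxide 16 (not isolated), via Grignard reagent 17 (not isolated), via oxamagnesacycle 18 (not isolated)
Conditions: 15, i-PrMgCl (1.0 equiv), THF, 0 °C; 9 (2.0 equiv), Mg, THF, rt; solutions combined, CuI (10 mol %), THF, 0 °C → rt; H2O
Reagents that add atoms: none
Why: The preformed chloromagnesium alkoxide 16 anchors the alkylcopper species generated from Grignard reagent 17 and catalytic CuI, the homoallyl group is delivered to the alkyne carbon next to CH2O and magnesium ends on the distal alkyne carbon, giving by net anti addition the five-membered oxamagnesacycle 18 (O–Mg–C=C–CH2), whose hydrolysis puts hydrogen where magnesium was. The closest known reaction type is the copper-catalysed anti-carbomagnesiation of 2-alkyn-1-ols with Grignard reagents, which has precedent for primary alkylmagnesium halides and for internal alkynols. No ring of the target is closed; the only ring formed is the transient magnesium chelate, closed by the C–Mg bond in an endo sense at the distal alkyne carbon and opened again on work-up. No stereocentre is created and the (S)-carbinol is untouched, while the geometry of the new trisubstituted olefin is dictated by the chelate: CH2O and Mg (later H) are held cis, so the incoming chain ends cis to the CH2CH(OTBS) branch, which is the E arrangement of the target. The step needs regioselectivity for the carbon next to CH2O, anti stereoselectivity and chemoselectivity for the alkyne; the first two are secured by the propargylic alkoxide of 15, the third by the inertness of the furan, the isolated olefins of 17 and the silyl ether (γ to the C–Mg bond, so no β-elimination) toward organomagnesium and organocopper reagents at room temperature. In this way a C16 and a C9 fragment, neither of which carries the geometry of this olefin, are joined and the olefin is set in the same operation.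

Step 8
Reactants: 19 (2E,5E)-2-[(3S)-3-[(tert-butyldimethylsilyl)oxy]-3-(furan-3-yl)propylidene]-6-methyl-8-(2,6,6-trimethylcyclohex-1-en-1-yl)oct-5-en-1-ol
Product: 21 4-[(1S,3E,7E)-1-[(tert-butyldimethylsilyl)oxy]-4-(hydroxymethyl)-8-methyl-10-(2,6,6-trimethylcyclohex-1-en-1-yl)deca-3,7-dien-1-yl]-5-hydroxyfuran-2(5H)-one, via endoperoxide 20 (not isolated)
Conditions: O2, hν (visible), tetraphenylporphyrin (cat.), i-Pr2NEt (5 equiv), CH2Cl2, −78 °C
Reagents that add atoms: dioxygen O=O
Why: [4+2] cycloaddition of singlet oxygen to the furan, the π system expected to react fastest at −78 °C, gives endoperoxide 20, from which the hindered amine should remove the less encumbered bridgehead hydrogen (remote from the silyloxyalkyl group) in a Kornblum–DeLaMare-type fragmentation that places C=O at the remote α-carbon and OH next to the substituent; the hemiacetal carbon forms as an epimer mixture that is erased in step 9.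

Step 9
Reactants: 21 4-[(1S,3E,7E)-1-[(tert-butyldimethylsilyl)oxy]-4-(hydroxymethyl)-8-methyl-10-(2,6,6-trimethylcyclohex-1-en-1-yl)deca-3,7-dien-1-yl]-5-hydroxyfuran-2(5H)-one
Product: 23 4-[(1S,3E,7E)-1-[(tert-butyldimethylsilyl)oxy]-4-(hydroxymethyl)-8-methyl-10-(2,6,6-trimethylcyclohex-1-en-1-yl)deca-3,7-dien-1-yl]furan-2(5H)-one, via hydroxy acid 22 (not isolated)
Conditions: NaBH4, EtOH, 0 °C; 1 M HCl to pH 3
Reagents that add atoms: none
Why: Under the basic borohydride conditions the γ-hydroxybutenolide is in ring–chain equilibrium with its formyl carboxylate, whose aldehyde is reduced chemoselectively, and acidification closes the γ-lactone (5-exo-trig) on the new primary alcohol, the only free hydroxyl within reach because the carbinol is silylated.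

Step 10
Reactants: 23 4-[(1S,3E,7E)-1-[(tert-butyldimethylsilyl)oxy]-4-(hydroxymethyl)-8-methyl-10-(2,6,6-trimethylcyclohex-1-en-1-yl)deca-3,7-dien-1-yl]furan-2(5H)-one
Product: 24 4-[(1S,3E,7E)-1-hydroxy-4-(hydroxymethyl)-8-methyl-10-(2,6,6-trimethylcyclohex-1-en-1-yl)deca-3,7-dien-1-yl]furan-2(5H)-one
Conditions: HF·pyridine, pyridine, THF, 0 °C → rt
Reagents that add atoms: none
Why: Fluoride cleavage of the secondary silyl ether under buffered, weakly acidic conditions should avoid the base-induced isomerisation or translactonisation of the butenolide that tetrabutylammonium fluoride could cause, and leaves the stereocentre intact.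

**Compound list**

1 | dihydro-β-ionone, 4-(2,6,6-trimethylcyclohex-1-en-1-yl)butan-2-one | CC(=O)CCC1=C(C)CCCC1(C)C | starting material
2 | lithium 4-(2,6,6-trimethylcyclohex-1-en-1-yl)but-1-en-2-olate | C=C(O[Li])CCC1=C(C)CCCC1(C)C | intermediate
3 | diethyl 4-(2,6,6-trimethylcyclohex-1-en-1-yl)but-1-en-2-yl phosphate | C=C(CCC1=C(C)CCCC1(C)C)OP(=O)(OCC)OCC | intermediate
4 | [4-(2,6,6-trimethylcyclohex-1-en-1-yl)but-1-yn-1-yl]lithium | [Li]C#CCCC1=C(C)CCCC1(C)C | intermediate
5 | 2-(but-3-yn-1-yl)-1,3,3-trimethylcyclohex-1-ene | C#CCCC1=C(C)CCCC1(C)C | intermediate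
6 | (E)-dimethyl[2-methyl-4-(2,6,6-trimethylcyclohex-1-en-1-yl)but-1-en-1-yl]alane | CC1=C(CC/C(C)=C/[Al](C)C)C(C)(C)CCC1 | intermediate
7 | lithium (E)-butyl(dimethyl)[2-methyl-4-(2,6,6-trimethylcyclohex-1-en-1-yl)but-1-en-1-yl]aluminate | CC1=C(CC/C(C)=C/[Al-](C)(C)CCCC)C(C)(C)CCC1.[Li+] | intermediate
8 | (E)-4-methyl-6-(2,6,6-trimethylcyclohex-1-en-1-yl)hex-3-en-1-ol | CC1=C(CC/C(C)=C/CCO)C(C)(C)CCC1 | intermediate
9 | 2-[(E)-6-bromo-3-methylhex-3-en-1-yl]-1,3,3-trimethylcyclohex-1-ene | CC1=C(CC/C(C)=C/CCBr)C(C)(C)CCC1 | intermediate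
10 | furan-3-carbaldehyde | O=Cc1ccoc1 | starting material
11 | (S)-2-{[1-(furan-3-yl)but-3-yn-1-yl]oxy}-4,4,5,5-tetramethyl-1,3,2-dioxaborolane | C#CC[C@H](OB1OC(C)(C)C(C)(C)O1)c1ccoc1 | intermediate
12 | (S)-1-(furan-3-yl)but-3-yn-1-ol | C#CC[C@H](O)c1ccoc1 | intermediate
13 | (S)-tert-butyl{[1-(furan-3-yl)but-3-yn-1-yl]oxy}dimethylsilane | C#CC[C@H](O[Si](C)(C)C(C)(C)C)c1ccoc1 | intermediate
14 | lithium acetylide of 13, {(S)-4-[(tert-butyldimethylsilyl)oxy]-4-(furan-3-yl)but-1-yn-1-yl}lithium | [Li]C#CC[C@H](O[Si](C)(C)C(C)(C)C)c1ccoc1 | intermediate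
15 | (S)-5-[(tert-butyldimethylsilyl)oxy]-5-(furan-3-yl)pent-2-yn-1-ol | OCC#CC[C@H](O[Si](C)(C)C(C)(C)C)c1ccoc1 | intermediate
16 | chloromagnesium (S)-5-[(tert-butyldimethylsilyl)oxy]-5-(furan-3-yl)pent-2-yn-1-olate | Cl[Mg]OCC#CC[C@H](O[Si](C)(C)C(C)(C)C)c1ccoc1 | intermediate
17 | [(E)-4-methyl-6-(2,6,6-trimethylcyclohex-1-en-1-yl)hex-3-en-1-yl]magnesium bromide | CC1=C(CC/C(C)=C/CC[Mg]Br)C(C)(C)CCC1 | intermediate
18 | 3-[(S)-2-[(tert-butyldimethylsilyl)oxy]-2-(furan-3-yl)ethyl]-4-[(E)-4-methyl-6-(2,6,6-trimethylcyclohex-1-en-1-yl)hex-3-en-1-yl]-2,5-dihydro-1,2-oxamagnesole | CC1=C(CC/C(C)=C/CCC2=C(C[C@H](O[Si](C)(C)C(C)(C)C)c3ccoc3)[Mg]OC2)C(C)(C)CCC1 | intermediate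
19 | (2E,5E)-2-[(3S)-3-[(tert-butyldimethylsilyl)oxy]-3-(furan-3-yl)propylidene]-6-methyl-8-(2,6,6-trimethylcyclohex-1-en-1-yl)oct-5-en-1-ol | CC1=C(CC/C(C)=C/CC/C(=C\C[C@H](O[Si](C)(C)C(C)(C)C)c2ccoc2)CO)C(C)(C)CCC1 | intermediate
20 | furan endoperoxide of 19 (5-substituted 2,3,7-trioxabicyclo[2.2.1]hept-5-ene; bridgehead configuration not controlled) | CC1=C(CC/C(C)=C/CC/C(=C\C[C@H](O[Si](C)(C)C(C)(C)C)C2=CC3OOC2O3)CO)C(C)(C)CCC1 | intermediate
21 | 4-[(1S,3E,7E)-1-[(tert-butyldimethylsilyl)oxy]-4-(hydroxymethyl)-8-methyl-10-(2,6,6-trimethylcyclohex-1-en-1-yl)deca-3,7-dien-1-yl]-5-hydroxyfuran-2(5H)-one (epimers at the hemiacetal carbon) | CC1=C(CC/C(C)=C/CC/C(=C\C[C@H](O[Si](C)(C)C(C)(C)C)C2=CC(=O)OC2O)CO)C(C)(C)CCC1 | intermediate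
22 | (2E,4S,6E,10E)-4-[(tert-butyldimethylsilyl)oxy]-3,7-bis(hydroxymethyl)-11-methyl-13-(2,6,6-trimethylcyclohex-1-en-1-yl)trideca-2,6,10-trienoic acid | CC1=C(CC/C(C)=C/CC/C(=C\C[C@H](O[Si](C)(C)C(C)(C)C)/C(CO)=C/C(=O)O)CO)C(C)(C)CCC1 | intermediate
23 | 4-[(1S,3E,7E)-1-[(tert-butyldimethylsilyl)oxy]-4-(hydroxymethyl)-8-methyl-10-(2,6,6-trimethylcyclohex-1-en-1-yl)deca-3,7-dien-1-yl]furan-2(5H)-one | CC1=C(CC/C(C)=C/CC/C(=C\C[C@H](O[Si](C)(C)C(C)(C)C)C2=CC(=O)OC2)CO)C(C)(C)CCC1 | intermediate
24 | 4-[(1S,3E,7E)-1-hydroxy-4-(hydroxymethyl)-8-methyl-10-(2,6,6-trimethylcyclohex-1-en-1-yl)deca-3,7-dien-1-yl]furan-2(5H)-one | CC1=C(CC/C(C)=C/CC/C(=C\C[C@H](O)C2=CC(=O)OC2)CO)C(C)(C)CCC1 | target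

**Step count**

Total steps: 10.
Longest linear sequence: 7 steps (steps 1–3 then 7–10; the branch of steps 4–6 then 7–10 is equally long).

**Steps most likely to fail**

Step 7. The carbometalation of an internal, β-branched alkynol by a primary alkyl Grignard reagent may be sluggish. The reagent could then be lost through protonation or copper-mediated homocoupling, or some addition could leak to the regioisomeric or syn adduct. The fallback sets out from alkynol 15 and bromide 9 and forms the same bond by cross-coupling. Hydroxyl-directed trans-hydrostannation of 15 (Bu3SnH, [Cp*RuCl]4 cat., CH2Cl2, rt) should place tin on the alkyne carbon next to CH2OH with hydrogen anti to it. This gives (S,Z)-5-[(tert-butyldimethylsilyl)oxy]-5-(furan-3-yl)-2-(tributylstannyl)pent-2-en-1-ol F1. Iododestannylation (I2, CH2Cl2, 0 °C) with retention gives (S,Z)-5-[(tert-butyldimethylsilyl)oxy]-5-(furan-3-yl)-2-iodopent-2-en-1-ol F2. Bromide 9 is converted with Zn dust and LiCl in THF into [(E)-4-methyl-6-(2,6,6-trimethylcyclohex-1-en-1-yl)hex-3-en-1-yl]zinc bromide F3. A Negishi sp3–sp2 coupling of F2 with F3 (Pd(OAc)2, SPhos, THF, rt; alkylzinc halides tolerate the free hydroxyl) proceeds with retention of olefin geometry and comes back to the route at 19.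

Step 8. Singlet oxygen may attack the tetrasubstituted ring olefin or the trisubstituted olefins in an ene reaction, or the endoperoxide may fragment in the other direction. The fallback moves the oxidation ahead of the fragment union, where no olefin is present. It sets out from alkynol 15, which is photooxygenated under the conditions of step 8 to 4-[(S)-1-[(tert-butyldimethylsilyl)oxy]-5-hydroxypent-3-yn-1-yl]-5-hydroxyfuran-2(5H)-one F4. Reduction as in step 9 gives (S)-4-[1-[(tert-butyldimethylsilyl)oxy]-5-hydroxypent-3-yn-1-yl]furan-2(5H)-one F5. Because a butenolide would not survive a Grignard reagent, the union is then made by the zinc route. Trans-hydrostannation (Bu3SnH, [Cp*RuCl]4 cat., CH2Cl2) gives (S,Z)-4-[1-[(tert-butyldimethylsilyl)oxy]-5-hydroxy-4-(tributylstannyl)pent-3-en-1-yl]furan-2(5H)-one F6. Iodination (I2, CH2Cl2, 0 °C) gives (S,Z)-4-[1-[(tert-butyldimethylsilyl)oxy]-5-hydroxy-4-iodopent-3-en-1-yl]furan-2(5H)-one F7. Negishi coupling of F7 with the alkylzinc bromide F3 (Pd(OAc)2, SPhos, THF, rt) comes back to the route at 23.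

Step 4. Facial discrimination may be insufficient for this small, electron-rich heteroaryl aldehyde, or an uncatalysed background addition may erode it. The fallback sets out from aldehyde 10 and replaces asymmetric catalysis by resolution. A zinc-mediated Barbier propargylation (propargyl bromide, Zn, THF–aq. NH4Cl) gives racemic 1-(furan-3-yl)but-3-yn-1-ol F8. Lipase-catalysed acylation (Candida antarctica lipase B, vinyl acetate, MTBE, 30 °C) should, by the usual enantiopreference of lipases for aryl carbinols, acetylate the (R)-enantiomer to (R)-1-(furan-3-yl)but-3-yn-1-yl acetate F9. The unreacted (S)-alcohol is separated by chromatography, which comes back to the route at 12.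

**Further compounds**

F1 | step 7 | (S,Z)-5-[(tert-butyldimethylsilyl)oxy]-5-(furan-3-yl)-2-(tributylstannyl)pent-2-en-1-ol | OC/C(=C/C[C@H](O[Si](C)(C)C(C)(C)C)c1ccoc1)[Sn](CCCC)(CCCC)CCCC
F2 | step 7 | (S,Z)-5-[(tert-butyldimethylsilyl)oxy]-5-(furan-3-yl)-2-iodopent-2-en-1-ol | OC/C(I)=C/C[C@H](O[Si](C)(C)C(C)(C)C)c1ccoc1
F3 | step 7 | [(E)-4-methyl-6-(2,6,6-trimethylcyclohex-1-en-1-yl)hex-3-en-1-yl]zinc bromide | CC1=C(CC/C(C)=C/CC[Zn]Br)C(C)(C)CCC1
F4 | step 8 | 4-[(S)-1-[(tert-butyldimethylsilyl)oxy]-5-hydroxypent-3-yn-1-yl]-5-hydroxyfuran-2(5H)-one | OCC#CC[C@H](O[Si](C)(C)C(C)(C)C)C1=CC(=O)OC1O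
F5 | step 8 | (S)-4-[1-[(tert-butyldimethylsilyl)oxy]-5-hydroxypent-3-yn-1-yl]furan-2(5H)-one | OCC#CC[C@H](O[Si](C)(C)C(C)(C)C)C1=CC(=O)OC1
F6 | step 8 | (S,Z)-4-[1-[(tert-butyldimethylsilyl)oxy]-5-hydroxy-4-(tributylstannyl)pent-3-en-1-yl]furan-2(5H)-one | OC/C(=C/C[C@H](O[Si](C)(C)C(C)(C)C)C1=CC(=O)OC1)[Sn](CCCC)(CCCC)CCCC
F7 | step 8 | (S,Z)-4-[1-[(tert-butyldimethylsilyl)oxy]-5-hydroxy-4-iodopent-3-en-1-yl]furan-2(5H)-one | OC/C(I)=C/C[C@H](O[Si](C)(C)C(C)(C)C)C1=CC(=O)OC1
F8 | step 4 | racemic 1-(furan-3-yl)but-3-yn-1-ol | C#CCC(O)c1ccoc1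
F9 | step 4 | (R)-1-(furan-3-yl)but-3-yn-1-yl acetate | C#CC[C@@H](OC(C)=O)c1ccoc1
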